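At the reading, 0.597 s after mixing, 5.0% of the starting material in this flask is converted, and the orders are asked at that moment, not at mixing.

starting material 0.20 M; second substrate 1.00 equiv; coupling partner 0.500 equiv; free catalyst 0.15 mol%; impurity 93 µM

    starting material + free catalyst ⇌ catalyst intermediate A (K1 = 1200 /M, k1 = 870 /M/s)
    coupling partner + catalyst intermediate A → free catalyst + target (k2 = 2300 /M/s)
    second substrate + free catalyst ⇌ catalyst intermediate B (K3 = 1.6 /M, k3 = 11000 /M/s)
    coupling partner + catalyst intermediate B → free catalyst + second product (k4 = 580 /M/s)
    coupling partner ⇌ dormant form (K5 = 1.9, k5 = 0.11 /s)
    free catalyst + impurity → spent catalyst (k6 = 4.9 × 10⁵ /M/s)

- apparent order in free catalyst when 5.0% of the starting material are converted (percent change of the rate of making target for one percent more free catalyst charged)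
- apparent order in second substrate when 5.0% of the starting material are converted (percent change of the rate of making target for one percent more second substrate charged)

By hand, freeze the catalytic round at the charged concentrations. Per free catalyst, catalyst intermediate B stands at x = 0.320, since it returns to free catalyst far faster than coupling partner turns it over. Catalyst intermediate A stands at the ratio of its making to its use, 0.757. The forms therefore sum to S = 2.08 per free catalyst.

The charge is 300 µM of catalyst against 93 µM of impurity. With free catalyst a share 1/S of what works, impurity lasts about 0.0205 s, far shorter than the time of reading. So the working catalyst W, charge minus impurity, is frozen at 207 µM.

One percent more charge raises W by the leverage L, charge over W, 1.45 percent. The rate of making target follows catalyst intermediate A, a fixed share of W while the concentrations stand frozen, so L is the floor of the order in free catalyst by hand, tightened from the 1 of an unpoisoned flask.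

From above, a flask with more catalyst reaches the reading sooner, with less coupling partner gone to the dormant form. In this flask that loss is a fraction near 0.0657 of the coupling partner by the reading, and step 2 is first order in coupling partner, so by hand the order stays below 1.54. In the frozen round second substrate enters through S, which gives −0.154.

The forecast reasons that “the active catalyst is the charge minus the impurity”, and its order in free catalyst stands inside the bracket.

| | order in free catalyst | order in second substrate |
|---|---|---|
| forecast | 1.48 | −0.155 |
| simulation | 1.5 | −0.15 |

Spent catalyst reads 31.0% of the catalyst charged at 2.00 s, and impurity 0% of its own charge. The poisoning step is the largest single effect on the order in free catalyst. With that step taken away, the whole charge works, so L gives a rate 1.45 times the actual one. When 5.0% of the starting material are converted, that run reads an order of 1.0 and a rate 1.46 times the actual one.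

The constants are made up; the flask was simulated.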